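Time drops out of the first question about these flasks, which is how much target each can hold.

| setting | alpha | beta | theta |
|---|---|---|---|
| electrophile | 0.30 M | 0.30 M (fed, over 1.0 min) | 0.30 M |
| nucleophile | 1.05 equiv | 1.05 equiv | 1.05 equiv |
| free base | 1.20 equiv (fed, over 1.0 min) | 1.20 equiv | 1.20 equiv |
| time | 80 s | 80 s | 80 s |
| remark | all else is in the flask from the start; the feed brings no volume worth counting | all else is in the flask from the start; the feed brings no volume worth counting | everything together at the start |

    electrophile + nucleophile → acid set free + target (k1 = 0.12 M⁻¹ s⁻¹)
    nucleophile + acid set free ⇌ protonated nucleophile, settled at all times (K2 = 420 M⁻¹)
    acid set free + free base ⇌ salt of the base, settled at all times (K3 = 50000 M⁻¹)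
    electrophile + target → side product (k4 = 0.12 M⁻¹ s⁻¹)

- percentages count the electrophile that a species holds: one side product counts as two
- run time (alpha): 80 s

- the flask that comes out highest in amount of target, in percent of the electrophile charged, or "all alike" when all lie within 1.5 percentage points (alpha / beta / theta / all alike)
- target at the end, in percent of the electrophile charged, alpha
- target at the end, in percent of the electrophile charged, beta
- target at the end, in percent of the electrophile charged, theta

What makes target rise or fall? Step 1 makes it and step 4 destroys it, so it rises while k1[nucleophile] beats k4[target]. Here k1 equals k4, a selectivity factor of 1.00, so control changes hands where [target] equals [nucleophile].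

And the electrophile? [Electrophile] multiplies both rates, so it cancels from their ratio, and with it the clock. So long as the acid takes no nucleophile away, target per nucleophile spent does not depend on how the electrophile goes in. With x the fraction of nucleophile not yet spent, the balance gives target = nucleophile charged × x ln(1/x). The crossing lies at x = 36.8%. This gives the crest, the nucleophile charge divided by e, 38.6% of the electrophile charged.

Doesn't the acid steal nucleophile? In theta at the start, K3[free base] is 18000 against 130 for K2[nucleophile], far greater, so the acid goes to the base. In alpha the base arrives over 1.0 min, and I have no hand figure for that. I hold alpha a little under theta.

Is 80 s long enough? Reaching the crest uses 94.1% of the electrophile charged. Theta should get close, since with the concentrations as charged the half-life of electrophile by step 1 alone is 18 s and that of target by step 4 alone is 19 s, both shorter than the run. Beta receives its last electrophile at 1.0 min and lags, but the top is flat: at x = 0.5 target still stands at 36.4%. I commit to theta at the crest and the others a little below, all alike, with beta the one that could leave the band of 1.5 percentage points.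

The forecast gave all alike, with 37.5%, 38% and 38.4% for alpha, beta and theta, holding that “the target is consumed about as readily as it forms”.

The simulation gives all alike: alpha 37.9%, beta 37.7%, theta 38.5%.

In beta, step 1 used electrophile 3.1 times as fast as step 4 at 41.1 s, and 1.2 times as fast at 80.0 s. Beta ended short of the crossing, with 44.5% of its nucleophile free against the 36.8% of the crest. A neighbour of beta charged with 0.630 equiv of nucleophile has a crest of 23.2%, and it ends with 23.1% target and 34.1% of its nucleophile free.

(The numbers of this flask come from no measurement; no experiment stands behind them.)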